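# Violacene by a chloronium-triggered 1,2-methyl shift

## Structural features

Violacene has one carbocycle, ring A. It is numbered here C1 (quaternary; bears CH3 = C9 and the (E)-2-chlorovinyl group C7=C8), C2 (CH2), C3 (Cl and CH2Br = C10), C4 (CHCl), C5 (CH2) and C6 (CHCl).

The four stereocentres form two vicinal pairs, C1/C6 and C3/C4, separated by the methylenes C2 and C5. The SMILES places the chlorines on C3, C4 and C6 and the chlorovinyl group all on one face, called the upper face. In the chair, C4–Cl, C6–Cl, C9 and C10 are equatorial, and C3–Cl and the chlorovinyl group are 1,3-diaxial.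

Two consequences follow. The C3/C4 dichloride is cis, so anti dichlorination of a ring alkene cannot give it. C6–Cl is a neopentyl secondary chloride, which is hard to make by substitution.

The tertiary chloride with its vicinal primary bromide is the most fragile unit, being prone to elimination and to reductive loss with low-valent metals. The secondary chlorides are sensitive to strong base, so bases and reducing metals have to be used early.

The real difficulty is the all-carbon quaternary C1 next to C6–Cl. Its relation to C3/C4 must be fixed, and the absolute configuration must be set in a molecule with no oxygen or nitrogen handle.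

The key step exploits two features of the C1–C6 bond. Cl on C6 is trans to C9 and cis to C7, which is the signature of an anti addition of Cl+ and CH3 across a C1=C6 alkene. In addition, C9 together with C7–C8 is an isopropyl group in which one methyl has moved from C7 to C1. The ten carbons are therefore those of a 1-isopropyl-3-methylbenzene.

## Logic of the disconnections

**13 ⇒ 12.** Cut C3–Cl and C10–Br. A tertiary chloride next to a primary bromide is the Markovnikov adduct of BrCl to a C3=C10 methylene group. This removes one stereocentre and the two most labile halides, so they appear only in the last step. The forward step must spare the chlorovinyl group. It must take Br+ on the lower face and Cl− on the upper (axial) face.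

**12 ⇒ 11.** Cut C4–Cl and replace it by C4–OH of the opposite configuration. An equatorial C4–Cl cis to C6–Cl cannot be delivered directly, because the upper face at C4 is the hindered one for electrophiles. An axial C4–O bond on the lower face, however, is open to backside attack. The forward step must invert without allylic transposition.

**11 ⇒ 10.** Reconnect the C4 oxygen to C3 and return one hydrogen to C10, which gives a C3–C4 oxirane on the lower face. The oxirane masks the second alkene through steps 4 to 6 and stores the C4 configuration. The forward isomerisation must keep the C4–O bond and take the hydrogen from C10, not from C2 or C5.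

**10 ⇒ 8.** Cut C8–Cl. An (E)-1-chloroalkene on a quaternary carbon is the hydrometalation–chlorination product of a terminal alkyne. Geometry and regiochemistry then follow from the bulk of C1. The forward step must be faster at the alkyne than at the oxirane.

**8 ⇒ 5.** Return C7≡C8 to C7(=O)–C8H3. The gain is a carbonyl group at C7, which is the retron of the key step. The forward step needs a strong base while a secondary chloride and an oxirane are present.

**5 ⇒ 4 (key).** Cut C6–Cl and C1–C9, and reconnect C9 to C7 as part of a dimethylcarbinol on a C1=C6 alkene. In one sentence: a chloronium-triggered 1,2-methyl shift in the monoepoxide 4 of a Birch-derived dienyl dimethylcarbinol. The cut removes the quaternary carbon, the neopentyl chloride and two stereocentres at once. It leaves the carbon skeleton of a simple arene. The forward step must add Cl and CH3 anti, on the correct faces with respect to the oxirane. Migration must also beat proton loss and oxygen capture.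

**4 ⇒ 3.** Cut C3–O and C4–O. The precursor is achiral and flat, so the whole absolute configuration rests on one catalytic epoxidation. The forward step must choose C3=C4 over C1=C6 and one enantiotopic face.

**3 ⇒ 2.** Remove the hydrogens added at C2 and C5 (rearomatisation). A 1,3-dialkylbenzene gives on dissolving-metal reduction exactly the 1,5-disubstituted 1,4-diene, which places both alkenes where they are needed. The forward step must not cleave the benzylic C7–O bond.

**2 ⇒ 1.** Cut one C7–CH3 bond, which leads to a commercial aryl methyl ketone and a methyl Grignard reagent.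

## Other disconnections considered

**Alternative 1:** this is the first cut that comes to mind. It cuts C1–C2 and C5–C6 in a Diels–Alder reaction of isoprene A1 with (Z)-3-chloro-2-methylacrolein A2 under a chiral Lewis acid. The adduct A3 would then undergo aldehyde-to-chlorovinyl olefination and halogenation of C3=C4.
- The larger HOMO coefficient of A1 lies at the CH2 next to the methyl-bearing carbon, and it pairs with the β-carbon of A2. The 1,4-dimethyl isomer A4 is therefore expected, not the 1,3-pattern of A3.
- Even with A3 in hand, anti addition of chlorine to C3=C4 gives the trans dichloride, whereas the target is cis.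
- C10 would still be an unfunctionalised methyl group.
- The cycloaddition thus settles C1/C6 only if its intrinsic regiochemistry is overturned, and it leaves C3/C4 unsolved.

**Alternative 2:** this cuts C1–C2 along the presumed biogenetic line. A chloronium-initiated cation–olefin cyclisation of the acyclic triene A5 would be run with a chemical Cl+ source or a vanadium-dependent haloperoxidase. Loss of a proton from C10 would lead to 12.
- The isolated C2=C3 alkene of A5 is more nucleophilic than the chlorodiene, so initiation is expected at the wrong site.
- A chloriranium ion at C1=C6 is conjugated with C7=C8 and should open to an allyl cation, which erases the anti stereospecificity.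
- No small reagent controls the absolute sense of chloriranium formation, and no enzyme of that class is known to accept this substrate.
- A5 already needs a (Z)-trisubstituted diene and a labile secondary allylic chloride, so little simplicity is gained.

**Alternative 3:** this cuts C1–C2 and C6–Cl and reconnects C2 to the future formyl carbon. The forward step is a ring-contracting chlorinative semipinacol rearrangement of the cycloheptadienol A6 to A3. The aldehyde of A3 would give the chlorovinyl group in one olefination step.
- It shares the anti-addition logic of the chosen plan, but the carbinol carbon of A6 bears a hydrogen, so a hydride shift competes with migration of C2.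
- Ring inversion of the seven-membered ring can present C2 on either face of the alkene. Because the carbinol stereocentre is destroyed, the two modes lead to enantiomers, and chirality transfer is not secured.
- The second trisubstituted alkene is unprotected towards Cl+.
- A6 requires a ring-expansion sequence, whereas 3 is two steps from a commodity ketone.

Key step: step 4

Assumption: the configuration is read from the SMILES as (1R,2S,4R,5R) in systematic numbering, which places C3–Cl and C4–Cl cis; the route is planned for this isomer.

## Route

Step 1
Reactants: 1 3'-methylacetophenone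
Product: 2 2-(3-methylphenyl)propan-2-ol
Conditions: MeMgBr, THF, 0 °C → rt; H2O
Reagents that add atoms: methylmagnesium bromide, C[Mg]Br
Why: Grignard addition to an aryl methyl ketone; it completes the ten-carbon set and creates the dimethylcarbinol C7 whose two methyl groups are equivalent.

Step 2
Reactants: 2 2-(3-methylphenyl)propan-2-ol
Product: 3 2-(5-methylcyclohexa-1,4-dien-1-yl)propan-2-ol
Conditions: Li, NH3 (l), THF, t-BuOH, −78 °C
Reagents that add atoms: none
Why: Birch reduction; alkyl-bearing carbons stay sp2, so a 1,3-dialkylbenzene is protonated at C2 and C5 and gives the 1,5-disubstituted 1,4-diene. In the basic medium the tertiary benzylic alcohol reacts as its alkoxide, a poor leaving group, which holds back cleavage of the C7–O bond.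

Step 3
Reactants: 3 2-(5-methylcyclohexa-1,4-dien-1-yl)propan-2-ol
Product: 4 2-[(1S,6R)-1-methyl-7-oxabicyclo[4.1.0]hept-3-en-3-yl]propan-2-ol
Conditions: D-fructose-derived Shi ketone (30 mol %), Oxone (2KHSO5·KHSO4·K2SO4, 1.0 equiv), K2CO3, Bu4NHSO4, MeCN–CH2(OMe)2 / aq Na2B4O7 buffer, 0 °C
Reagents that add atoms: Oxone, active component potassium peroxymonosulfate, [K+].[O-]S(=O)(=O)OO
Why: Shi epoxidation through the spiro dioxirane transition state. C3=C4 is more electron-rich and much less hindered than C1=C6, which carries the inductively deactivating tertiary carbinol. The D-fructose-derived ketone should deliver oxygen with the facial sense established for 1-substituted cyclohexenes, which corresponds to the (1S,6R) oxirane on the lower face.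

Step 4
Reactants: 4 2-[(1S,6R)-1-methyl-7-oxabicyclo[4.1.0]hept-3-en-3-yl]propan-2-ol
Product: 5 1-[(1S,3R,4R,6R)-4-chloro-1,3-dimethyl-7-oxabicyclo[4.1.0]heptan-3-yl]ethan-1-one
Conditions: 1,3-dichloro-5,5-dimethylhydantoin (DCDMH, 0.55 equiv), NaHCO3 (s), CH2Cl2, −40 → 0 °C, dark
Reagents that add atoms: 1,3-dichloro-5,5-dimethylhydantoin, CC1(C)N(Cl)C(=O)N(Cl)C1=O
Why: The closest known reaction type is the halogenative semipinacol rearrangement of a tertiary allylic alcohol, here with chlorine as electrophile and methyl as migrating group. DCDMH transfers Cl+ to C1=C6, the only alkene left, to give an unsymmetrical chloriranium ion with most C–Cl bonding at C6 and the charge at tertiary C1; the methyl group on C7 that stands antiperiplanar to the weakened C1–Cl bond migrates to C1 while the hydantoin anion takes the O–H proton and C7 becomes the ketone carbon. No ring is closed: ring A is kept and the 1-isopropyl-3-methyl skeleton becomes the 1-ethyl-1,3-dimethyl skeleton of 13. C6 and C1 are set together by the anti course of the addition, so Cl is trans to the new C1 methyl and cis to the acetyl group, as the target requires. Their relation to C3/C4 is controlled by the oxirane: Cl+ reaches C6 on the face that carries C4–H and not the oxirane oxygen (less hindrance, no lone-pair or dipole repulsion), and the methyl group then enters C1 on the face where its 1,3-neighbour on C3 is the small, bent-back oxygen and not the C3 methyl group. The step needs migration to beat loss of an allylic proton and closure of the carbinol oxygen onto C1: C7 bears no hydrogen so no hydride shift competes, its two methyl groups are equivalent so one is always aligned, formation of the C=O bond makes the shift strongly exergonic, and low temperature in a non-basic, non-nucleophilic medium disfavours proton loss. The oxirane oxygen cannot trap the cation, since a bond to C1 or C6 would place an oxetane inside a tricyclic oxonium ion. The β-chloro ketone 5 cannot lose HCl through an enolate because C1 has no hydrogen.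

Step 5
Reactants: 5 1-[(1S,3R,4R,6R)-4-chloro-1,3-dimethyl-7-oxabicyclo[4.1.0]heptan-3-yl]ethan-1-one
Product: 8 (1S,3R,4R,6R)-4-chloro-3-ethynyl-1,3-dimethyl-7-oxabicyclo[4.1.0]heptane, via enol phosphate 6 (not isolated), via lithium acetylide 7 (not isolated)
Conditions: LiN(i-Pr)2 (1.1 equiv), THF, −78 °C; ClP(O)(OEt)2; LiN(i-Pr)2 (2.3 equiv), −78 → 0 °C; H2O
Reagents that add atoms: none
Why: Methyl ketone to terminal alkyne by the enol phosphate elimination method. Only C8 can be deprotonated because C1 is quaternary, so the enolate and its O-phosphate are single regioisomers. At low temperature the bulky amide should leave the poor chloride leaving group at C6 and the trisubstituted oxirane untouched.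

Step 6
Reactants: 8 (1S,3R,4R,6R)-4-chloro-3-ethynyl-1,3-dimethyl-7-oxabicyclo[4.1.0]heptane
Product: 10 (1S,3R,4R,6R)-4-chloro-3-[(E)-2-chloroethenyl]-1,3-dimethyl-7-oxabicyclo[4.1.0]heptane, via alkenylzirconocene chloride 9 (not isolated)
Conditions: Cp2Zr(H)Cl (1.3 equiv), CH2Cl2, rt; N-chlorosuccinimide, 0 °C
Reagents that add atoms: N-chlorosuccinimide, O=C1CCC(=O)N1Cl
Why: Hydrozirconation followed by halogenolysis. Syn addition places zirconium on the terminal carbon C8, away from quaternary C1, and chlorinolysis with retention gives the (E)-chloroalkene. A terminal alkyne reacts much faster with Cp2Zr(H)Cl than an oxirane or an alkyl chloride.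

Step 7
Reactants: 10 (1S,3R,4R,6R)-4-chloro-3-[(E)-2-chloroethenyl]-1,3-dimethyl-7-oxabicyclo[4.1.0]heptane
Product: 11 (1R,4R,5R)-5-chloro-4-[(E)-2-chloroethenyl]-4-methyl-2-methylidenecyclohexan-1-ol
Conditions: Cp2TiCl2 (2.5 equiv), Mn dust, THF, rt; 1 M HCl
Reagents that add atoms: none
Why: Isomerisation of a trisubstituted epoxide to an exo-methylene allylic alcohol by Cp2TiCl (trivalent titanium). Homolysis breaks the C3–O bond to give the tertiary C3 radical, so the C4–O bond and its configuration are kept. A second Cp2TiCl then removes a hydrogen from C10 rather than from neopentyl C2, and unactivated alkyl and vinyl chlorides are not reduced by this reagent.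

Step 8
Reactants: 11 (1R,4R,5R)-5-chloro-4-[(E)-2-chloroethenyl]-4-methyl-2-methylidenecyclohexan-1-ol
Product: 12 (1R,2R,4S)-2,4-dichloro-1-[(E)-2-chloroethenyl]-1-methyl-5-methylidenecyclohexane
Conditions: PPh3, Cl3CC(O)CCl3, CH2Cl2, −20 → 0 °C
Reagents that add atoms: hexachloroacetone, ClC(Cl)(Cl)C(=O)C(Cl)(Cl)Cl
Why: Appel-type chlorination; the PPh3/hexachloroacetone variant is the one known to convert secondary allylic alcohols with inversion and little transposition. In the chair with C6–Cl equatorial the C4–O bond is axial on the lower face, so backside attack from the upper face is open and places the new chloride equatorial and cis to C6–Cl.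

Step 9
Reactants: 12 (1R,2R,4S)-2,4-dichloro-1-[(E)-2-chloroethenyl]-1-methyl-5-methylidenecyclohexane
Product: 13 violacene, (1R,2S,4R,5R)-1-(bromomethyl)-1,2,4-trichloro-5-[(E)-2-chloroethenyl]-5-methylcyclohexane
Conditions: N-bromosuccinimide, HCl (dioxane), CH2Cl2, −78 → −40 °C, dark
Reagents that add atoms: N-bromosuccinimide, O=C1CCC(=O)N1Br; hydrogen chloride, Cl
Why: Electrophilic bromochlorination with BrCl made in the flask; Markovnikov opening puts Cl on tertiary C3 and Br on C10, and the chlorovinyl group is too electron-poor and hindered to compete. Br+ should bridge C3=C10 from the lower face, away from the axial chlorovinyl group, and chloride then opens at C3 anti, giving axial C3–Cl and equatorial CH2Br. The opposite course would force the larger CH2Br group into a 1,3-diaxial contact with the chlorovinyl group.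

## Compound list

1 | 3'-methylacetophenone | CC(=O)c1cccc(C)c1 | starting material
2 | 2-(3-methylphenyl)propan-2-ol | Cc1cccc(c1)C(C)(C)O | intermediate
3 | 2-(5-methylcyclohexa-1,4-dien-1-yl)propan-2-ol | CC1=CCC=C(C1)C(C)(C)O | intermediate
4 | 2-[(1S,6R)-1-methyl-7-oxabicyclo[4.1.0]hept-3-en-3-yl]propan-2-ol | C[C@]12CC(=CC[C@H]1O2)C(C)(C)O | intermediate
5 | 1-[(1S,3R,4R,6R)-4-chloro-1,3-dimethyl-7-oxabicyclo[4.1.0]heptan-3-yl]ethan-1-one | C[C@]12C[C@](C)(C(C)=O)[C@H](Cl)C[C@H]1O2 | intermediate
6 | diethyl 1-[(1S,3R,4R,6R)-4-chloro-1,3-dimethyl-7-oxabicyclo[4.1.0]heptan-3-yl]ethenyl phosphate | C[C@]12C[C@](C)(C(=C)OP(=O)(OCC)OCC)[C@H](Cl)C[C@H]1O2 | intermediate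
7 | lithium acetylide of 8 | C[C@]12C[C@](C)(C#C[Li])[C@H](Cl)C[C@H]1O2 | intermediate
8 | (1S,3R,4R,6R)-4-chloro-3-ethynyl-1,3-dimethyl-7-oxabicyclo[4.1.0]heptane | C[C@]12C[C@](C)(C#C)[C@H](Cl)C[C@H]1O2 | intermediate
9 | (E)-alkenylzirconocene chloride from 8, Zr on C8 | C[C@]12C[C@](C)(/C=C/[Zr](Cl)(C3C=CC=C3)C3C=CC=C3)[C@H](Cl)C[C@H]1O2 | intermediate
10 | (1S,3R,4R,6R)-4-chloro-3-[(E)-2-chloroethenyl]-1,3-dimethyl-7-oxabicyclo[4.1.0]heptane | C[C@]12C[C@](C)(/C=C/Cl)[C@H](Cl)C[C@H]1O2 | intermediate
11 | (1R,4R,5R)-5-chloro-4-[(E)-2-chloroethenyl]-4-methyl-2-methylidenecyclohexan-1-ol | C[C@]1(/C=C/Cl)CC(=C)[C@H](O)C[C@H]1Cl | intermediate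
12 | (1R,2R,4S)-2,4-dichloro-1-[(E)-2-chloroethenyl]-1-methyl-5-methylidenecyclohexane | C[C@]1(/C=C/Cl)CC(=C)[C@@H](Cl)C[C@H]1Cl | intermediate
13 | violacene, (1R,2S,4R,5R)-1-(bromomethyl)-1,2,4-trichloro-5-[(E)-2-chloroethenyl]-5-methylcyclohexane | C[C@]1(/C=C/Cl)C[C@](Cl)(CBr)[C@@H](Cl)C[C@H]1Cl | target

## Step count and least certain steps

Total step count: 9. Longest linear sequence: 9 steps (1 → 13).

**Step 4 (key step).**
- Risk: an unactivated methyl group migrates slowly. Loss of an allylic proton from C2 or C5 could therefore outrun it; this is ene-type chlorination, followed by easy aromatisation.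
- Risk: closure of the carbinol oxygen onto C1 could also outrun the shift.
- Risk: facial selectivity rests on a small oxirane and may be incomplete.
- Fallback: it sets out from 4 and comes back at 5, and it separates C–C from C–Cl bond formation.
- Hydroxyl-directed epoxidation of C1=C6 (VO(acac)2, t-BuOOH), anti to the existing oxirane, would give the trans bis-epoxide F1.
- A chelating Lewis acid (ZnBr2, CH2Cl2) would trigger the epoxide semipinacol rearrangement, with methyl migrating anti to the C1–O bond, to the β-hydroxy ketone F2.
- The C6–OH of F2 lies on the face where chlorine is wanted and the carbon is neopentyl, so substitution would go through the C6 radical.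
- Acylation with ClC(O)CO2Me (Et3N, DMAP) would give the methyl oxalate F3, and CsOH would give the cesium oxalate F4.
- Photoredox deoxychlorination ([Ir(dF(CF3)ppy)2(dtbbpy)]PF6, Cl3CCO2Et, blue light) would then give 5. The C6 configuration would then rest on substrate bias alone.

**Step 3.**
- Risk: site selectivity between two trisubstituted alkenes may be incomplete, and over-oxidation may occur.
- Risk: the catalyst must distinguish a methyl group from a ring CH2, which may limit enantioselectivity.
- Fallback: it sets out from 3 and comes back at 5 by reversing the order of the two alkene functionalisations.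
- A catalytic enantioselective chlorination/semipinacol rearrangement would be run on 3 with DCDMH and (DHQD)2PHAL or (DHQ)2PHAL, whichever gives the required sense.
- This would use binding of the carbinol OH to the catalyst to steer Cl+ to C1=C6, and it would give the chloro ketone alkene F5.
- Epoxidation of the remaining C3=C4 alkene with mCPBA, from the lower face opposite the axial acetyl group, would then give 5.

**Step 5.**
- Risk: while the mixture warms with excess amide base, E2 loss of HCl across C5–C6 may set in.
- Risk: base-induced isomerisation of the oxirane may also occur.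
- Fallback: it sets out from 5 and comes back at 8 without strong base.
- NaBH4 would reduce the ketone to the secondary alcohol F6, and the Burgess reagent would give the vinyl compound F7 by syn elimination.
- Ozonolysis (O3, then Me2S) would give the aldehyde F8.
- The Ohira–Bestmann reagent (K2CO3, MeOH) would return the lost carbon and give 8.

**Step 8.**
- Risk: the axial C4–O bond is aligned with the π-system and the CH2 terminus is unhindered, so attack with allylic transposition may compete.
- Risk: ionisation would erode the inversion.
- Risk: the product may drift to the primary allylic chloride.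
- Fallback: it sets out from 11 and comes back at 13 by removing the alkene before the substitution.
- Hydroxyl-directed epoxidation (VO(acac)2, t-BuOOH) on the lower face would give the spiro-epoxy alcohol F9.
- PPh3/CCl4 would invert C4 without any allylic pathway and give the spiro-epoxy chloride F10, which continues as described under step 9.

**Step 9.**
- Risk: C4–Cl destabilises positive charge at C3, so chloride may open the bromonium ion at C10 instead.
- Risk: reversible bromonium formation leaves the facial outcome to the opening step.
- Fallback: it sets out from 12 and comes back at 13, with the face fixed in an irreversible step.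
- mCPBA should attack the methylene group from the open lower face and give the spiro-epoxy chloride F10.
- Anhydrous HCl (CH2Cl2, −78 °C) should open F10 at tertiary C3 with inversion to give the chlorohydrin F11.
- CBr4/PPh3 would then convert the primary alcohol into the bromide 13.

## Further compounds

F1 | step 4 | 2-[(1S,3S,5R,7R)-1-methyl-4,8-dioxatricyclo[5.1.0.0(3,5)]octan-3-yl]propan-2-ol | C[C@]12C[C@]3(C(C)(C)O)O[C@@H]3C[C@H]1O2
F2 | step 4 | 1-[(1S,3S,4R,6R)-4-hydroxy-1,3-dimethyl-7-oxabicyclo[4.1.0]heptan-3-yl]ethan-1-one | C[C@]12C[C@](C)(C(C)=O)[C@H](O)C[C@H]1O2
F3 | step 4 | methyl oxalate ester of F2 | C[C@]12C[C@](C)(C(C)=O)[C@H](OC(=O)C(=O)OC)C[C@H]1O2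
F4 | step 4 | cesium oxalate half-ester of F2 | C[C@]12C[C@](C)(C(C)=O)[C@H](OC(=O)C(=O)[O-])C[C@H]1O2.[Cs+]
F5 | step 3 | 1-[(1R,6R)-6-chloro-1,3-dimethylcyclohex-3-en-1-yl]ethan-1-one | C[C@]1(C(C)=O)CC(C)=CC[C@H]1Cl
F6 | step 5 | 1-[(1S,3R,4R,6R)-4-chloro-1,3-dimethyl-7-oxabicyclo[4.1.0]heptan-3-yl]ethan-1-ol (either carbinol epimer) | C[C@]12C[C@](C)(C(C)O)[C@H](Cl)C[C@H]1O2
F7 | step 5 | (1S,3R,4R,6R)-4-chloro-3-ethenyl-1,3-dimethyl-7-oxabicyclo[4.1.0]heptane | C[C@]12C[C@](C)(C=C)[C@H](Cl)C[C@H]1O2
F8 | step 5 | (1S,3R,4R,6R)-4-chloro-1,3-dimethyl-7-oxabicyclo[4.1.0]heptane-3-carbaldehyde | C[C@]12C[C@](C)(C=O)[C@H](Cl)C[C@H]1O2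
F9 | step 8 | (3R,4R,6R,7R)-6-chloro-7-[(E)-2-chloroethenyl]-7-methyl-1-oxaspiro[2.5]octan-4-ol | C[C@]1(/C=C/Cl)C[C@@]2(CO2)[C@H](O)C[C@H]1Cl
F10 | step 9 | (3R,4S,6R,7R)-4,6-dichloro-7-[(E)-2-chloroethenyl]-7-methyl-1-oxaspiro[2.5]octane | C[C@]1(/C=C/Cl)C[C@@]2(CO2)[C@@H](Cl)C[C@H]1Cl
F11 | step 9 | [(1S,2S,4R,5R)-1,2,4-trichloro-5-[(E)-2-chloroethenyl]-5-methylcyclohexyl]methanol | C[C@]1(/C=C/Cl)C[C@](Cl)(CO)[C@@H](Cl)C[C@H]1Cl
A1 | alternative 1 | isoprene | C=CC(C)=C
A2 | alternative 1 | (Z)-3-chloro-2-methylprop-2-enal | Cl/C=C(/C)C=O
A3 | alternative 1 | (1R,6R)-6-chloro-1,3-dimethylcyclohex-3-ene-1-carbaldehyde | C[C@]1(C=O)CC(C)=CC[C@H]1Cl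
A4 | alternative 1 | (1R,6R)-6-chloro-1,4-dimethylcyclohex-3-ene-1-carbaldehyde | C[C@]1(C=O)CC=C(C)C[C@H]1Cl
A5 | alternative 2 | (1E,3Z,6S)-1,6-dichloro-3,7-dimethylocta-1,3,7-triene | C=C(C)[C@@H](Cl)C/C=C(C)\C=C\Cl
A6 | alternative 3 | (1S)-2,6-dimethylcyclohepta-2,5-dien-1-ol | CC1=CCC=C(C)[C@@H](O)C1
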